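Readings and results are calculated for an exercise; noise was put on by code.

I had no constants for this chemistry, so I looked in the readings for one that could carry over to the cedar charge.

the same everywhere: free catalyst 0.00600 M

| charge | starting material | partner | time |
|---|---|---|---|
| birch | 0.600 M | 0.720 M |  |
| alder | 0.300 M | 0.420 M |  |
| elm | 0.600 M | 1.40 M |  |
| cedar | 0.600 M | 4.70 M | 160 min |

| run | time / min | [starting material] / M |
|---|---|---|
| birch run | 27 | 0.285 |
| birch run | 53 | 0.177 |
| birch run | 80 | 0.126 |
| birch run | 110 | 0.097 |
| birch run | 130 | 0.082 |
| birch run | 160 | 0.067 |
| alder run | 27 | 0.162 |
| alder run | 53 | 0.107 |
| alder run | 80 | 0.067 |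
| alder run | 110 | 0.046 |
| alder run | 130 | 0.044 |
| alder run | 160 | 0.034 |
| elm run | 27 | 0.285 |
| elm run | 53 | 0.190 |
| elm run | 80 | 0.149 |
| elm run | 110 | 0.125 |
| elm run | 130 | 0.107 |
| elm run | 160 | 0.096 |

(scatter of a reading: 0.003 M)

- the power of [starting material] that the first rate follows, about the charge of the birch run; measure it at two percent of starting material made into target (one fixed amount of target, the same in the runs compared)
- the power of [partner] that the first rate follows, about the charge of the birch run; measure it at two percent of starting material made into target
- starting material in the cedar run at 160 min, as a share of the starting material charged

- Overall: starting material + partner -> target, with free catalyst as catalyst.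
- Constant volume, constant temperature.
- What is held in complexes is read along with the free species.
- "The second partner" is partner.
- An order is taken over about fifteen percent of the charge, up and down.

At 160 min the elm run held 0.096 M of starting material against 0.067 M in the birch run, although elm carried more partner, so I took partner to shorten the catalyst's working life and read late elm as a flask whose catalyst had stopped. If starting material, at concentration S, then goes by a second-order loss with itself, the reciprocal of S climbs straight in time. Between 80 min and 160 min it climbed at 0.0463 L mol⁻¹ min⁻¹, and I named this slope g, the tail constant; the scatter of the last reading moves it by 8.79%.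

That gave me two extremes for cedar. In the first the catalyst lasts, S keeps the first-order pace of early elm, 0.0276 min⁻¹, and 1.21% of the charge is left at 160 min. In the second the catalyst stops at once, and the share left is one over one plus charge times g times time, 18.4%. I expected the cedar run between them and close to the second, since its partner stands 3.36 times that of elm, and I committed to about 18.4%.

The forecast, holding that “the partner ties up catalyst reversibly and also kills it”, gave orders of 0.9 (0.65 to 1.05) in starting material and 0.2 (−0.1 to 0.5) in partner, and 50% (25% to 80%) left in cedar, which is more than my figure.

The flask gave orders of 0.49 in starting material and 0.067 in partner, and 18.9% left in the cedar run.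

    free catalyst + starting material → catalyst-substrate complex (3.900 L mol⁻¹ min⁻¹)
    catalyst-substrate complex + partner → loaded catalyst (16.08 L mol⁻¹ min⁻¹)
    loaded catalyst → target + free catalyst (2.280 min⁻¹)
    2 starting material → homo dimer (0.02142 L mol⁻¹ min⁻¹)
    free catalyst + partner → spent catalyst + partner (0.03576 L mol⁻¹ min⁻¹)

The tail constant had put the cedar run at 18.4%, and the reason for so low a share is the path pairing starting material into homo dimer: the cedar run without that path holds 86.9% at 160 min, against 18.9% with it. I used the same g on the alder run: taking the integral of S squared up to the first reading as charge times that reading times the time, it gives 0.0608 M of starting material paired away by 27 min. Of the 0.300 M charged to the alder run, 0.138 M had gone by that reading, and target reached 0.0750 M at 24.5 min, which leaves 0.0630 M not accounted for by target.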